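Thursday's run held more partner than Tuesday's, 0.16 M against 0.040 M, and it gave a mean [target] of 0.0465 M against 0.0248 M, with [intermediate] at 0.0483 M against 0.0138 M.

all flasks: substrate 0.10 M

| flask | partner | remark | time |
|---|---|---|---|
| Tuesday's | 0.040 M | run made earlier |  |
| Thursday's | 0.16 M | run made earlier |  |
| flask | 0.0800 M |  | 12 h |

- Tuesday's (time / h: target / %, intermediate / %): 3.00: 24.9, 14.0; 6.00: 25.2, 13.8; 8.00: 25.0, 13.8; 12.0: 24.6, 13.9; 15.0: 24.2, 13.7
- Thursday's (time / h: target / %, intermediate / %): 3.00: 46.2, 48.0; 6.00: 46.6, 48.2; 8.00: 47.0, 49.0; 12.0: 46.5, 48.3; 15.0: 46.3, 48.0

(standard deviation of a reading: 0.3 percentage points)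

- the numbers in the tables scatter by 0.3 percentage points (one standard deviation)
- the reaction counts as stopped when no species that holds the substrate changes by six tenths of a point or more over the second half of the time

* which holds at 12 h: what has brought the reaction to rest, or that it has not come to rest (it is still moving / forward and back rates have come level / the partner has run out first / all of the substrate has reacted)
* amount of target at 12 h, in percent of the substrate charged
* amount of intermediate at 12 h, in percent of the substrate charged

Neither run moved by more than 1 percentage point after 3.00 h, and Thursday's readings left, by difference, 0.00518 M substrate and 0.0652 M partner free. So I read that rest as a balance: substrate + partner ⇌ intermediate ⇌ target + by-product, with one by-product per target.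

Then [target]²/[intermediate] is the equilibrium constant of the second step. It read 0.0444 M and 0.0448 M, which lie 0.00427 apart in powers of ten, while the partner charge moved 0.602. I carried their mean, the split quantity Q, 0.0446 M. At this balance [intermediate]/[target] equals [target]/Q, so the quantity compares two amounts.

Thursday's run also read [intermediate]/([substrate][partner]) as 143 M⁻¹. For this flask I began with free partner at 0.00800 M, split the bound amount by Q, and corrected with that constant. Free partner became 0.00834 M, which gave [target] 0.0385 M and [intermediate] 0.0332 M, or 38.5% and 33.2%.

The forecast gave forward and back rates have come level, 38.5% target and 33.2% intermediate: “So both are equilibria.”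

The flask gave forward and back rates have come level, with 38.6% target and 33.1% intermediate.

    intermediate ⇌ target + by-product (K = 0.0450 M, k = 0.00490 s⁻¹)
    substrate + partner ⇌ intermediate (K = 140 M⁻¹, k = 1.40 M⁻¹ s⁻¹)

The flask's slowest mode had a half-life of 0.939 min, far shorter than the 12 h allowed. Its first step relaxed faster than its second, in 0.188 min against 0.868 min, and at 120 h the flask still held 38.6% target. In this flask [target]/Q came to 0.865 and [intermediate]/[target] to 0.858. In the flask charged with 0.17 M substrate, which held 23.9% target and 21.5% intermediate, [target]/Q came to 0.911 and [intermediate]/[target] to 0.900.

Readings and results are calculated from invented constants; scatter was added.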